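**Strategy**

The whole plan hangs on taking ring B apart at two bonds, O1–C7a and C3–C3a (benzofuran numbering). Ring A holds its ether oxygen and its benzylic carbon on two neighbouring carbons (C7a, C3a) and is otherwise substituted only at C5, para to O1, so plain benzyne can stand in for ring A and C5 can be addressed afterwards. In a single operation the alkoxide of O-silylated α-hydroxy-γ-butyrolactone adds to benzyne (from the ortho-silyl aryl triflate) and the resulting aryl anion is acylated by the lactone carbonyl: ring B closes and the hydroxyethyl arm that becomes the Cα enal is released. Dynamic transfer hydrogenation, Mitsunobu inversion and para-functionalisation follow.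

Key step: step 2

Remark: C1' is the carbinol carbon on C5 and Cα the enal carbon on C2; the sense of hydride delivery in steps 4 and 8 is assumed to follow the usual aryl-ketone model of the TsDPEN–ruthenium catalysts, and the enantiomeric catalyst would be used if analysis showed the opposite.

**Route**

Step 1
Reactants: 1 racemic 3-hydroxyoxolan-2-one
Product: 2 racemic 3-[(trimethylsilyl)oxy]oxolan-2-one
Conditions: TMSCl, Et3N, CH2Cl2, 0 °C to rt; distil
Reagents that add atoms: chlorotrimethylsilane, C[Si](C)(C)Cl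
Why: Routine O-silylation of a secondary alcohol (silyl ether formation), which removes the only O–H from the key step and lets fluoride release the alkoxide there.

Step 2
Reactants: 2 racemic 3-[(trimethylsilyl)oxy]oxolan-2-one; 3 2-(trimethylsilyl)phenyl trifluoromethanesulfonate
Product: 8 racemic 2-(2-hydroxyethyl)-1-benzofuran-3(2H)-one, via benzyne 4 (not isolated), via lactone alkoxide 5 (not isolated), via aryl anion 6 (not isolated), via hemiketal alkoxide 7 (not isolated)
Conditions: CsF (3 equiv), 2 (1.5 equiv), THF, 65 °C, slow addition of 3; then AcOH, H2O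
Reagents that add atoms: none
Why: Proposed new method: fluoride removes both trimethylsilyl groups, so benzyne 4 and the lactone alkoxide 5 are released together in a flask that contains no O–H; 5 adds to the aryne (O1–C7a), the ortho aryl anion 6 attacks the lactone carbonyl (C3a–C3) and the tetrahedral alkoxide 7 collapses with loss of the ring oxygen, which leaves the C3 ketone and the hydroxyethyl arm on C2. The nearest established chemistry is aryne insertion accompanied by acyl migration, by which salicylate esters are annulated to xanthones and β-keto esters undergo aryne acyl-alkylation; what is untested is an aliphatic α-oxido lactone as the partner. Ring B closes in a 5-exo-trig attack of the aryl anion on the carbonyl. No stereocentre is controlled here: C2 forms racemic and stays epimerisable through its aromatic enol, which step 4 turns to advantage. The selectivity needed is acylation of the aryl anion ahead of its protonation (plain O-arylation), secured by the five-membered transition state, the silyl-masked hydroxyl and THF as a solvent without acidic C–H. Regiochemistry does not arise because benzyne is symmetrical.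

Step 3
Reactants: 8 racemic 2-(2-hydroxyethyl)-1-benzofuran-3(2H)-one
Product: 9 racemic 2-[2-(tert-butyldimethylsilyloxy)ethyl]-1-benzofuran-3(2H)-one
Conditions: TBSCl, imidazole, CH2Cl2, 0 °C to rt
Reagents that add atoms: tert-butyldimethylsilyl chloride, CC(C)(C)[Si](C)(C)Cl
Why: Standard imidazole-mediated silylation of a primary alcohol, which also pulls any cyclic hemiketal form of 8 over to the open ketone.

Step 4
Reactants: 9 racemic 2-[2-(tert-butyldimethylsilyloxy)ethyl]-1-benzofuran-3(2H)-one
Product: 10 (2R,3R)-2-[2-(tert-butyldimethylsilyloxy)ethyl]-2,3-dihydro-1-benzofuran-3-ol (cis)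
Conditions: RuCl[(S,S)-TsDPEN](p-cymene) (cat.), HCO2H/Et3N (2:3), EtOAc, 40 °C
Reagents that add atoms: none
Why: Noyori asymmetric transfer hydrogenation run as a dynamic kinetic resolution: C2 epimerises through the aromatic 3-hydroxybenzofuran enol in the amine-rich medium, the (S,S) catalyst should deliver hydride to the C3 face that gives the (S) alcohol from simple aryl ketones (here named 3R because C2 outranks C3a) and does so anti to the C2 chain, so the cis (2R,3R) alcohol should result.

Step 5
Reactants: 10 (2R,3R)-2-[2-(tert-butyldimethylsilyloxy)ethyl]-2,3-dihydro-1-benzofuran-3-ol; 11 tiglic acid, (2E)-2-methylbut-2-enoic acid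
Product: 12 (2R,3S)-2-[2-(tert-butyldimethylsilyloxy)ethyl]-2,3-dihydro-1-benzofuran-3-yl (2E)-2-methylbut-2-enoate (trans)
Conditions: PPh3, DIAD, toluene, 0 °C to rt
Reagents that add atoms: tiglic acid (compound 11), C/C=C(\C)C(=O)O
Why: Mitsunobu esterification displaces the oxyphosphonium by tiglate in an SN2 step, inverting C3 from R to S and giving the trans ester, and any leakage through the benzylic cation should also be captured anti to the C2 chain.

Step 6
Reactants: 12 (2R,3S)-2-[2-(tert-butyldimethylsilyloxy)ethyl]-2,3-dihydro-1-benzofuran-3-yl (2E)-2-methylbut-2-enoate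
Product: 13 (2R,3S)-5-bromo-2-[2-(tert-butyldimethylsilyloxy)ethyl]-2,3-dihydro-1-benzofuran-3-yl (2E)-2-methylbut-2-enoate
Conditions: NBS, MeCN, 0 °C to rt, dark
Reagents that add atoms: N-bromosuccinimide, O=C1CCC(=O)N1Br
Why: Electrophilic aromatic bromination of an aryl ether goes para to O1, that is at C5, and polar, dark conditions keep the electron-poor tiglate alkene and the benzylic C–H out of radical chemistry.

Step 7
Reactants: 13 (2R,3S)-5-bromo-2-[2-(tert-butyldimethylsilyloxy)ethyl]-2,3-dihydro-1-benzofuran-3-yl (2E)-2-methylbut-2-enoate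
Product: 15 (2R,3S)-5-acetyl-2-[2-(tert-butyldimethylsilyloxy)ethyl]-2,3-dihydro-1-benzofuran-3-yl (2E)-2-methylbut-2-enoate, via enol ether 14 (not isolated)
Conditions: Bu3Sn[C(OEt)=CH2], PdCl2(PPh3)2 (cat.), toluene, 100 °C; then 0.5 M HCl, THF, 0 °C
Reagents that add atoms: tributyl(1-ethoxyvinyl)stannane, CCOC(=C)[Sn](CCCC)(CCCC)CCCC; water, O
Why: Stille coupling with the 1-ethoxyvinyl stannane (an acetyl anion equivalent) and brief mild acid hydrolysis of the aryl enol ether is a standard conversion of an aryl bromide to an aryl methyl ketone that tolerates esters and a primary silyl ether.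

Step 8
Reactants: 15 (2R,3S)-5-acetyl-2-[2-(tert-butyldimethylsilyloxy)ethyl]-2,3-dihydro-1-benzofuran-3-yl (2E)-2-methylbut-2-enoate
Product: 16 (2R,3S)-2-[2-(tert-butyldimethylsilyloxy)ethyl]-5-[(1R)-1-hydroxyethyl]-2,3-dihydro-1-benzofuran-3-yl (2E)-2-methylbut-2-enoate
Conditions: RuCl[(R,R)-TsDPEN](p-cymene) (cat.), HCO2H/Et3N (5:2), EtOAc, 30 °C
Reagents that add atoms: none
Why: Noyori asymmetric transfer hydrogenation of an aryl methyl ketone, in which the (R,R) catalyst should give the (R)-1-arylethanol by aryl/methyl face discrimination while the tiglate esters and their alkenes stay untouched.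

Step 9
Reactants: 16 (2R,3S)-2-[2-(tert-butyldimethylsilyloxy)ethyl]-5-[(1R)-1-hydroxyethyl]-2,3-dihydro-1-benzofuran-3-yl (2E)-2-methylbut-2-enoate; 11 tiglic acid
Product: 17 (1R)-1-[(2R,3S)-2-[2-(tert-butyldimethylsilyloxy)ethyl]-3-{[(2E)-2-methylbut-2-enoyl]oxy}-2,3-dihydro-1-benzofuran-5-yl]ethyl (2E)-2-methylbut-2-enoate
Conditions: tiglic acid, DCC, DMAP (cat.), CH2Cl2, 0 °C to rt
Reagents that add atoms: tiglic acid (compound 11), C/C=C(\C)C(=O)O
Why: Steglich esterification acylates the hydroxyl oxygen without touching the C1'–O bond, so the 1'R configuration is retained.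

Step 10
Reactants: 17 the silyl ether bis-tiglate
Product: 18 (1R)-1-[(2R,3S)-2-(2-hydroxyethyl)-3-{[(2E)-2-methylbut-2-enoyl]oxy}-2,3-dihydro-1-benzofuran-5-yl]ethyl (2E)-2-methylbut-2-enoate
Conditions: HF·pyridine, pyridine, THF, 0 °C to rt
Reagents that add atoms: none
Why: Fluoride cleavage of a primary TBS ether with pyridine-buffered HF is selective and should leave the two ionisable benzylic esters in place.

Step 11
Reactants: 18 the primary alcohol bis-tiglate
Product: 19 (1R)-1-[(2R,3S)-3-{[(2E)-2-methylbut-2-enoyl]oxy}-2-(2-oxoethyl)-2,3-dihydro-1-benzofuran-5-yl]ethyl (2E)-2-methylbut-2-enoate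
Conditions: Dess–Martin periodinane, NaHCO3, CH2Cl2, 0 °C to rt
Reagents that add atoms: none
Why: Dess–Martin oxidation stops at the aldehyde under near-neutral conditions, which avoids base-induced β-elimination of the aryloxy group; the aldehyde is used without storage.

Step 12
Reactants: 19 the β-aryloxy aldehyde
Product: 21 (1R)-1-[(2R,3S)-3-{[(2E)-2-methylbut-2-enoyl]oxy}-2-(3-oxoprop-1-en-2-yl)-2,3-dihydro-1-benzofuran-5-yl]ethyl (2E)-2-methylbut-2-enoate, via Mannich base 20 (not isolated)
Conditions: Eschenmoser's salt, Et3N, CH2Cl2, 0 °C to rt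
Reagents that add atoms: dimethylmethyleneiminium iodide (Eschenmoser's salt), C=[N+](C)C.[I-]
Why: Mannich reaction of the aldehyde enol with the iminium salt followed by in situ E1cB loss of dimethylamine (α-methylenation) should give the 2-substituted acrolein without involving C2.

**Compound list**

1 | racemic 3-hydroxyoxolan-2-one | OC1CCOC1=O | starting material
2 | racemic 3-[(trimethylsilyl)oxy]oxolan-2-one | C[Si](C)(C)OC1CCOC1=O | intermediate
3 | 2-(trimethylsilyl)phenyl trifluoromethanesulfonate | C[Si](C)(C)c1ccccc1OS(=O)(=O)C(F)(F)F | starting material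
4 | benzyne (1,2-didehydrobenzene) | C1#CC=CC=C1 | intermediate
5 | cesium 2-oxooxolan-3-olate (lactone alkoxide, racemic) | [Cs+].[O-]C1CCOC1=O | intermediate
6 | cesium 2-[(2-oxooxolan-3-yl)oxy]phenide (aryl anion) | [Cs+].O=C1OCCC1Oc1[c-]cccc1 | intermediate
7 | cesium 2,3-dihydrofuro[3,2-b][1]benzofuran-8b(3aH)-olate (cis-fused hemiketal alkoxide, racemic) | [Cs+].[O-]C12OCCC1Oc1ccccc12 | intermediate
8 | racemic 2-(2-hydroxyethyl)-1-benzofuran-3(2H)-one | O=C1c2ccccc2OC1CCO | intermediate
9 | racemic 2-[2-(tert-butyldimethylsilyloxy)ethyl]-1-benzofuran-3(2H)-one | CC(C)(C)[Si](C)(C)OCCC1Oc2ccccc2C1=O | intermediate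
10 | (2R,3R)-2-[2-(tert-butyldimethylsilyloxy)ethyl]-2,3-dihydro-1-benzofuran-3-ol (cis) | CC(C)(C)[Si](C)(C)OCC[C@H]1Oc2ccccc2[C@H]1O | intermediate
11 | tiglic acid, (2E)-2-methylbut-2-enoic acid | C/C=C(\C)C(=O)O | starting material
12 | (2R,3S)-2-[2-(tert-butyldimethylsilyloxy)ethyl]-2,3-dihydro-1-benzofuran-3-yl (2E)-2-methylbut-2-enoate (trans) | CC(C)(C)[Si](C)(C)OCC[C@H]1Oc2ccccc2[C@@H]1OC(=O)/C(C)=C/C | intermediate
13 | (2R,3S)-5-bromo-2-[2-(tert-butyldimethylsilyloxy)ethyl]-2,3-dihydro-1-benzofuran-3-yl (2E)-2-methylbut-2-enoate | CC(C)(C)[Si](C)(C)OCC[C@H]1Oc2ccc(Br)cc2[C@@H]1OC(=O)/C(C)=C/C | intermediate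
14 | (2R,3S)-2-[2-(tert-butyldimethylsilyloxy)ethyl]-5-(1-ethoxyethenyl)-2,3-dihydro-1-benzofuran-3-yl (2E)-2-methylbut-2-enoate | CC(C)(C)[Si](C)(C)OCC[C@H]1Oc2ccc(C(=C)OCC)cc2[C@@H]1OC(=O)/C(C)=C/C | intermediate
15 | (2R,3S)-5-acetyl-2-[2-(tert-butyldimethylsilyloxy)ethyl]-2,3-dihydro-1-benzofuran-3-yl (2E)-2-methylbut-2-enoate | CC(C)(C)[Si](C)(C)OCC[C@H]1Oc2ccc(C(C)=O)cc2[C@@H]1OC(=O)/C(C)=C/C | intermediate
16 | (2R,3S)-2-[2-(tert-butyldimethylsilyloxy)ethyl]-5-[(1R)-1-hydroxyethyl]-2,3-dihydro-1-benzofuran-3-yl (2E)-2-methylbut-2-enoate | CC(C)(C)[Si](C)(C)OCC[C@H]1Oc2ccc([C@@H](C)O)cc2[C@@H]1OC(=O)/C(C)=C/C | intermediate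
17 | (1R)-1-[(2R,3S)-2-[2-(tert-butyldimethylsilyloxy)ethyl]-3-{[(2E)-2-methylbut-2-enoyl]oxy}-2,3-dihydro-1-benzofuran-5-yl]ethyl (2E)-2-methylbut-2-enoate | CC(C)(C)[Si](C)(C)OCC[C@H]1Oc2ccc([C@@H](C)OC(=O)/C(C)=C/C)cc2[C@@H]1OC(=O)/C(C)=C/C | intermediate
18 | (1R)-1-[(2R,3S)-2-(2-hydroxyethyl)-3-{[(2E)-2-methylbut-2-enoyl]oxy}-2,3-dihydro-1-benzofuran-5-yl]ethyl (2E)-2-methylbut-2-enoate | OCC[C@H]1Oc2ccc([C@@H](C)OC(=O)/C(C)=C/C)cc2[C@@H]1OC(=O)/C(C)=C/C | intermediate
19 | (1R)-1-[(2R,3S)-3-{[(2E)-2-methylbut-2-enoyl]oxy}-2-(2-oxoethyl)-2,3-dihydro-1-benzofuran-5-yl]ethyl (2E)-2-methylbut-2-enoate | O=CC[C@H]1Oc2ccc([C@@H](C)OC(=O)/C(C)=C/C)cc2[C@@H]1OC(=O)/C(C)=C/C | intermediate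
20 | Mannich base: (1R)-1-[(2R,3S)-2-[1-(dimethylamino)-3-oxopropan-2-yl]-3-{[(2E)-2-methylbut-2-enoyl]oxy}-2,3-dihydro-1-benzofuran-5-yl]ethyl (2E)-2-methylbut-2-enoate (mixture at the new α-carbon) | CN(C)CC(C=O)[C@H]1Oc2ccc([C@@H](C)OC(=O)/C(C)=C/C)cc2[C@@H]1OC(=O)/C(C)=C/C | intermediate
21 | CNP0292799.1, (1R)-1-[(2R,3S)-3-{[(2E)-2-methylbut-2-enoyl]oxy}-2-(3-oxoprop-1-en-2-yl)-2,3-dihydro-1-benzofuran-5-yl]ethyl (2E)-2-methylbut-2-enoate | C=C(C=O)[C@H]1Oc2ccc([C@@H](C)OC(=O)/C(C)=C/C)cc2[C@@H]1OC(=O)/C(C)=C/C | target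

**Summary**

Total step count: 12. Longest linear sequence: 12 steps (1 to 21).

Steps most likely to fail:

1. Step 2 (key step). The aryl anion may be protonated before it acylates, the lactone alkoxide may oligomerise by transesterification, or the released primary alkoxide may be arylated a second time. The fallback uses known chemistry, sets out from 1 and returns at 8. Mitsunobu etherification of 1 with methyl salicylate (PPh3, DIAD, THF) should give methyl 2-[(2-oxooxolan-3-yl)oxy]benzoate F1. A Dieckmann-type intramolecular Claisen condensation of the lactone enolate onto the methyl ester (LiN(SiMe3)2, THF, −78 to 0 °C) should then close ring B as the spiro keto lactone 3H-spiro[1-benzofuran-2,3'-oxolane]-2',3-dione F2. Acid hydrolysis with decarboxylation of this α-acyl lactone (dilute H2SO4, dioxane, 90 °C) should open the lactone and deliver 8.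

2. Step 5 (Mitsunobu). The activated benzylic alcohol may eliminate towards the aromatic benzofuran, which would erase both ring stereocentres, or capture by the weakly acidic tiglic acid may be slow. The fallback sets out from 10 and returns at 12, separating inversion from tigloylation. Mitsunobu reaction with the more acidic 4-nitrobenzoic acid (PPh3, DIAD, toluene) should give (2R,3S)-2-[2-(tert-butyldimethylsilyloxy)ethyl]-2,3-dihydro-1-benzofuran-3-yl 4-nitrobenzoate F3. Methanolysis (K2CO3, MeOH) should give the trans alcohol (2R,3S)-2-[2-(tert-butyldimethylsilyloxy)ethyl]-2,3-dihydro-1-benzofuran-3-ol F4. Steglich esterification with 11 (DCC, DMAP) then proceeds with retention and gives 12.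

3. Step 12 (α-methylenation). Under amine conditions the β-aryloxy aldehyde may open by retro-oxa-Michael reaction (epimerisation at C2 or fragmentation), and the liberated amine may add to the product enal. The fallback sets out from 19 and returns at 21 without an equilibrating enolate. Kinetic silylation (TBSOTf, Et3N, CH2Cl2, −78 °C) should give the enol silyl ether (1R)-1-[(2R,3S)-2-[2-(tert-butyldimethylsilyloxy)ethenyl]-3-{[(2E)-2-methylbut-2-enoyl]oxy}-2,3-dihydro-1-benzofuran-5-yl]ethyl (2E)-2-methylbut-2-enoate F5. Base-free Mannich reaction of F5 with Eschenmoser's salt should give the Mannich base 20. N-Oxidation (mCPBA, CH2Cl2, −20 °C) should give the N-oxide of 20 F6, which should undergo Cope elimination on warming to rt and give 21.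

**Further compounds**

F1 | step 2 | methyl 2-[(2-oxooxolan-3-yl)oxy]benzoate (racemic) | COC(=O)c1ccccc1OC1CCOC1=O
F2 | step 2 | racemic 3H-spiro[1-benzofuran-2,3'-oxolane]-2',3-dione | O=C1OCCC12Oc1ccccc1C2=O
F3 | step 5 | (2R,3S)-2-[2-(tert-butyldimethylsilyloxy)ethyl]-2,3-dihydro-1-benzofuran-3-yl 4-nitrobenzoate | CC(C)(C)[Si](C)(C)OCC[C@H]1Oc2ccccc2[C@@H]1OC(=O)c1ccc(cc1)[N+](=O)[O-]
F4 | step 5 | (2R,3S)-2-[2-(tert-butyldimethylsilyloxy)ethyl]-2,3-dihydro-1-benzofuran-3-ol (trans) | CC(C)(C)[Si](C)(C)OCC[C@H]1Oc2ccccc2[C@@H]1O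
F5 | step 12 | (1R)-1-[(2R,3S)-2-[2-(tert-butyldimethylsilyloxy)ethenyl]-3-{[(2E)-2-methylbut-2-enoyl]oxy}-2,3-dihydro-1-benzofuran-5-yl]ethyl (2E)-2-methylbut-2-enoate (E/Z mixture) | CC(C)(C)[Si](C)(C)OC=C[C@H]1Oc2ccc([C@@H](C)OC(=O)/C(C)=C/C)cc2[C@@H]1OC(=O)/C(C)=C/C
F6 | step 12 | N-oxide of Mannich base 20 | C[N+](C)([O-])CC(C=O)[C@H]1Oc2ccc([C@@H](C)OC(=O)/C(C)=C/C)cc2[C@@H]1OC(=O)/C(C)=C/C
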